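Assumption: the target is achiral, so racemic methyl 2‑hydroxybut‑3‑enoate is used and the sp3 centres of 12–15 are carried as unseparated diastereomer mixtures; commercial stearoyl chloride serves as the C18 building block.

## Analysis of the target

Target 17 is a monocyclic 1,4‑benzoquinone. With the ring numbered C1 (carbonyl), C2 (hydroxyl), C3 (hexadecyl), C4 (carbonyl), C5 (methoxy) and C6 (hydrogen), five of six ring carbons are substituted and four carry oxygen. There is no stereocentre, so any sp3 centre in an intermediate may be carried as a mixture. The sensitive groups are the electrophilic, redox‑active quinone, the acidic C2 hydroxyl (a vinylogous acid, nucleophilic at O and at C3) and the C5 methoxy group (a vinylogous ester open to addition–elimination and hydrolysis). The difficulty is regiochemical: the C2 and C5 oxygens are electronically near‑equivalent, yet one must be free and the other methylated, and the chain must sit between C2 and C4. Routes that first build a dihydroxyquinone or an arene therefore end with a selective O‑alkylation, O‑dealkylation or ring C–H oxidation. The strategy rests on C5=C6, the only ring double bond that carries hydrogen and at the same time an enol ether conjugated to the C4 ketone. Opening the ring there leaves a 1‑methoxyvinyl ketone terminus (C5, C4) and a vinyl carbinol terminus (C6, C1) on a chain in which each oxygen has a different form: methyl enol ether (C5), ketone (C4), and two carbinols (C1, C2).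

## Retrosynthetic reasoning

**17 ⇒ 16 ⇒ 15 (no bond cut).** Target 17 is the enol tautomer of ene‑triketone 16: the C3 hydrogen, flanked by the C2 and C4 carbonyls, moves to the C2 oxygen. Triketone 16 is the double oxidation product of vicinal diol 15. The oxidation level is lowered at C1/C2, not at C4, because this turns the two oxygens that must differ from the C5 methoxy into plain carbinols and makes C1–C3 sp3. Forward, both carbinols must be oxidised without C1–C2 cleavage and without β‑elimination of the C2 oxygen.

**15 ⇒ 14 (protecting groups).** The diol is carried as bis‑silyl ether 14, so that no free hydroxyl sits β to the ketone or next to a metal carbene during ring formation. Forward, a mild desilylation is needed that leaves the enol ether and the β‑oxygenated ketone intact.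

**14 ⇒ 13 (C5=C6 cut, key disconnection).** The ring double bond of 14 is opened by retro‑metathesis to the acyclic diene 13, each former ring carbon gaining a terminal methylene. This bond is chosen because it is the only trisubstituted, hydrogen‑bearing ring alkene; the C2=C3 alkene is tetrasubstituted and appears only in the final tautomerisation. The cut also leaves a chain that needs only carbonyl chemistry. Forward, the catalyst must load at the vinyl carbinol end and close a six‑membered ring onto the 1,1‑disubstituted enol ether olefin, expelling the two terminal methylenes.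

**13 ⇒ 12 ⇒ 6 + 10 (C2–C3 cut).** Removing one silyl group gives β‑hydroxy ketone 12, an aldol retron: C3 is α to the C4 ketone and C2 bears oxygen. Cutting C2–C3 gives ketone 6, which holds the whole alkyl chain, the C4 carbonyl and the C5 methoxyvinyl unit, and aldehyde 10, which supplies C2, C1 and the vinyl group. Ketone 6 has a single enolisable position, so regiochemistry is automatic. The three new sp3 centres need no control.

**6 ⇒ 2 + 4 (C4–C5 cut); 4 ⇐ 3; 2 ⇐ 1.** The acyl–vinyl bond is cut to Weinreb amide 2 and the acyl‑anion equivalent 4, made by metalation of enol ether 3. This places the C5 methoxy at the outset as part of a two‑carbon reagent and fixes the chain length from the C18 acid derivative 1.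

**10 ⇐ 8 ⇐ 7.** The α‑silyloxy aldehyde comes from ester 8 by partial reduction, and 8 from hydroxy ester 7 by silylation. Both oxygens that become C1 and C2 of the ring thus enter as defined functions on a four‑carbon piece.

## Alternatives that were turned down

**Alternative 1: cyclobutenone ring expansion.**
- Disconnection: the C4–C5 ring bond. C1–C4 come from a four‑membered ring derived from a squaric diester, C5 and C6 from a 2‑methoxyvinyl group.
- Forward key step: heating 2‑hexadecyl‑4‑hydroxy‑3‑isopropoxy‑4‑[(Z)‑2‑methoxyvinyl]cyclobut‑2‑en‑1‑one A1 opens the ring (4π) to a dienyl ketene. 6π closure and tautomerisation give 3‑hexadecyl‑2‑isopropoxy‑5‑methoxybenzene‑1,4‑diol A2. Oxidation and removal of the isopropyl group would follow.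
- For: A1 needs only two organometallic additions and one rearrangement. The thermal cascade is reagent‑free and concentration‑independent, its regiochemistry follows well‑understood rules, and it reaches the aromatic oxidation level directly in about five or six steps.
- Against: it needs a 2‑methoxyvinyl organolithium, far less accessible than 3, and clean 1,2‑additions to the squarate core. The last step must cleave the isopropyl vinylogous ester at C2 while sparing the methyl vinylogous ester at C5, a discrimination between two similar alkoxy groups.
- Comparison: this alternative is stronger in length and in reliability of ring formation. The chosen route offers instead a C5 methoxy that is the only ether throughout and a C2 oxygen unmasked by oxidation, not by selective dealkylation, from bulk linear starting materials.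

**Alternative 2: oxalate double Claisen annulation.**
- Disconnection: the C2–C3 and C6–C1 ring bonds. C1 and C2 come from an oxalic diester, C3–C6 from a 1,2‑diketone.
- Forward key step: the bis‑enolate of icosane‑2,3‑dione A3 is acylated twice under alkoxide to give 3‑hexadecyl‑2,5‑dihydroxy‑1,4‑benzoquinone A4. Mono‑O‑methylation at the C5 hydroxyl would finish the synthesis.
- For: A3 is simply the enol ether hydrolysis product of 6, so 17 would be reached in about five steps from 1 without protecting groups or a transition metal.
- Against: enolisable 1,2‑diketones self‑condense readily under alkoxide. The ring‑closing acylation must pass through a dianion at the hindered chain‑bearing carbon, which alkoxide generates only in low concentration. The final methylation must pick the C5 hydroxyl over the C2 hydroxyl of A4, which differ only in their neighbour (hydrogen versus chain), so mono‑ and dimethyl ether mixtures are expected.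
- Comparison: this alternative is clearly stronger in step economy. The chosen route spends about four more steps to place the methyl group unambiguously.

**Alternative 3: polyketide‑type aldol aromatisation.**
- Disconnection: the C3–C4 ring bond of an arene folded from a linear tetraketide.
- Forward key step: methyl 3,5,7‑trioxotricosanoate A5 in mild aqueous hydroxide cyclises by attack of its C2 methylene on the C7 ketone and dehydrates to methyl 6‑hexadecyl‑2,4‑dihydroxybenzoate A6.
- For: the cyclisation is biomimetic and robust, and runs concentrated in water without metals.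
- Against: A5 needs polyanion acylation chemistry and can also close by Claisen or pyrone pathways. A6 has one carbon too many and two ring oxygens too few. It must be decarboxylated to 5‑hexadecylbenzene‑1,3‑diol A7, mono‑methylated, oxidised to the quinone and hydroxylated at the last C–H next to the chain, for roughly ten steps overall.
- Comparison: the ring‑forming step is more dependable than a metathesis onto a hindered enol ether olefin. The chosen route is shorter after ring closure and brings all four oxygens in with the chain, so no aromatic C–H oxidation or sacrificial carbon is needed.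

Key step: step 7

## Route

Step 1
Reactants: 1 stearoyl chloride (octadecanoyl chloride)
Product: 2 N‑methoxy‑N‑methyloctadecanamide
Conditions: MeNH(OMe)·HCl, Et3N, CH2Cl2, 0 °C to rt
Reagents that add atoms: N,O‑dimethylhydroxylamine hydrochloride, CNOC.Cl
Why: N‑acylation of the hydroxylamine by the acid chloride (Weinreb amide formation); no competing functionality is present.

Step 2
Reactants: 2 N‑methoxy‑N‑methyloctadecanamide; 3 methyl vinyl ether
Product: 6 2‑methoxyicos‑1‑en‑3‑one, via 1‑methoxyvinyllithium 4 (not isolated), via lithium hemiaminal alkoxide 5 (not isolated)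
Conditions: 3 (excess), t‑BuLi, THF, −78 to 0 °C; then 2, −78 to 0 °C; then H2O
Reagents that add atoms: none
Why: α‑Lithiation of the enol ether gives the acyl‑anion equivalent 4, and Weinreb ketone synthesis follows: the chelated tetrahedral adduct 5 does not collapse until the quench, so a second addition cannot occur.

Step 3
Reactants: 7 methyl 2‑hydroxybut‑3‑enoate (racemic)
Product: 8 methyl 2‑(tert‑butyldimethylsilyloxy)but‑3‑enoate (racemic)
Conditions: TBSCl, imidazole, DMF, 0 °C to rt
Reagents that add atoms: tert‑butyldimethylsilyl chloride, CC(C)(C)[Si](C)(C)Cl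
Why: Standard imidazole‑promoted silylation of a secondary alcohol; the mild base does not move the β,γ‑double bond into conjugation.

Step 4
Reactants: 8 methyl 2‑(tert‑butyldimethylsilyloxy)but‑3‑enoate
Product: 10 2‑(tert‑butyldimethylsilyloxy)but‑3‑enal (racemic, used crude), via aluminium hemiacetal 9 (not isolated)
Conditions: i‑Bu2AlH (1.1 equiv), CH2Cl2, −78 °C; MeOH, then aq. KNaC4H4O6, −78 °C to rt
Reagents that add atoms: none
Why: Partial reduction of an α‑silyloxy ester: the tetrahedral aluminium hemiacetal 9 is stable at −78 °C and releases the aldehyde only on hydrolysis, as in the standard preparation of α‑silyloxy aldehydes from lactate‑type esters. The aldehyde is used at once to avoid double‑bond migration.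

Step 5
Reactants: 6 2‑methoxyicos‑1‑en‑3‑one; 10 2‑(tert‑butyldimethylsilyloxy)but‑3‑enal
Product: 12 6‑(tert‑butyldimethylsilyloxy)‑4‑hexadecyl‑5‑hydroxy‑2‑methoxyocta‑1,7‑dien‑3‑one (all diastereomers), via lithium enolate 11 (not isolated)
Conditions: LiN(i‑Pr)2, THF, −78 °C; then 10, −78 °C; AcOH/THF quench at −78 °C
Reagents that add atoms: none
Why: Kinetic deprotonation at the only enolisable carbon (C4) and lithium aldol addition to the aldehyde; the α‑methoxy group makes the enone β‑carbon electron‑rich, which suppresses conjugate self‑addition. The three sp3 centres are formed without control because all are destroyed later, and silyl migration between the vicinal oxygens is harmless since both are silylated alike in step 6.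

Step 6
Reactants: 12 6‑(tert‑butyldimethylsilyloxy)‑4‑hexadecyl‑5‑hydroxy‑2‑methoxyocta‑1,7‑dien‑3‑one
Product: 13 5,6‑bis(tert‑butyldimethylsilyloxy)‑4‑hexadecyl‑2‑methoxyocta‑1,7‑dien‑3‑one (all diastereomers)
Conditions: TBSOTf, 2,6‑lutidine, CH2Cl2, −78 to 0 °C
Reagents that add atoms: tert‑butyldimethylsilyl trifluoromethanesulfonate, CC(C)(C)[Si](C)(C)OS(=O)(=O)C(F)(F)F
Why: Silyl triflate with a hindered pyridine base silylates hindered secondary aldol hydroxyls quickly at low temperature, which removes the retro‑aldol pathway; the buffered medium leaves the ketone‑conjugated enol ether untouched.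

Step 7
Reactants: 13 5,6‑bis(tert‑butyldimethylsilyloxy)‑4‑hexadecyl‑2‑methoxyocta‑1,7‑dien‑3‑one
Product: 14 4,5‑bis(tert‑butyldimethylsilyloxy)‑6‑hexadecyl‑2‑methoxycyclohex‑2‑en‑1‑one (all diastereomers)
Conditions: second‑generation Grubbs catalyst (H2IMes)(PCy3)Cl2Ru=CHPh (10 mol %, two portions), degassed toluene, 0.005 M, 80 °C, Ar sparge
Reagents that add atoms: none
Why: Ring‑closing olefin metathesis by the Chauvin mechanism: after PCy3 dissociation the ruthenium benzylidene undergoes [2+2] cycloaddition and cycloreversion with the monosubstituted C7=C8 vinyl group of 13, placing the alkylidene on C7. This alkylidene adds intramolecularly across the 1,1‑disubstituted C1=C2 enol ether olefin with ruthenium on the terminal CH2, and cycloreversion of the ruthenacyclobutane releases 14 and Ru=CH2, which carries the chain, the two terminal CH2 groups leaving as ethylene. The closest known reaction type is ring‑closing metathesis of a terminal olefin onto a 1,1‑disubstituted enol ether olefin to give a cyclic α‑alkoxy enone. The one ring is closed as a six‑membered carbocycle (chain atoms C2–C7) with the new C2=C7 double bond endocyclic, the most favourable ring size for this reaction. No stereocentre is created, and the three existing sp3 centres are carried as a mixture because all become sp2 in the target. The step needs site‑selective initiation, which the contrast between the open vinyl group and the hindered, donor‑ and acceptor‑substituted enol ether olefin should secure. It also needs cyclisation to outrun intermolecular cross‑metathesis, which high dilution, the entropic advantage of six‑ring closure and removal of ethylene by sparging should secure. The ketone, enol ether and silyl ethers are inert to the catalyst.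

Step 8
Reactants: 14 4,5‑bis(tert‑butyldimethylsilyloxy)‑6‑hexadecyl‑2‑methoxycyclohex‑2‑en‑1‑one
Product: 15 6‑hexadecyl‑4,5‑dihydroxy‑2‑methoxycyclohex‑2‑en‑1‑one (all diastereomers, used directly)
Conditions: HF·pyridine, pyridine, THF, 0 °C to rt; then sat. aq. NaHCO3
Reagents that add atoms: none
Why: Fluoride‑driven Si–O cleavage under buffered, weakly acidic, non‑aqueous conditions, chosen over basic fluoride to avoid E1cB loss of the β‑oxygen and over aqueous mineral acid to spare the enol ether.

Step 9
Reactants: 15 6‑hexadecyl‑4,5‑dihydroxy‑2‑methoxycyclohex‑2‑en‑1‑one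
Product: 17 3‑hexadecyl‑2‑hydroxy‑5‑methoxycyclohexa‑2,5‑diene‑1,4‑dione (target), via ene‑triketone 16 (not isolated)
Conditions: (COCl)2, DMSO, CH2Cl2, −78 °C; Et3N, −78 to 0 °C; then 1 M aq. HCl
Reagents that add atoms: none
Why: Double Swern oxidation; activated DMSO oxidises vicinal diols to 1,2‑diketones without C–C cleavage because no cyclic ester intermediate is involved. The resulting triketone 16 enolises spontaneously at the doubly activated C3–H to the conjugated hydroxyquinone, and the acid wash releases it from its ammonium salt.

## Compound list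

1 | stearoyl chloride (octadecanoyl chloride) | CCCCCCCCCCCCCCCCCC(=O)Cl | starting material
2 | N‑methoxy‑N‑methyloctadecanamide | CCCCCCCCCCCCCCCCCC(=O)N(C)OC | intermediate
3 | methyl vinyl ether | COC=C | starting material
4 | 1‑methoxyvinyllithium (not isolated) | [Li]C(=C)OC | intermediate
5 | lithium 2‑methoxy‑3‑[methoxy(methyl)amino]icos‑1‑en‑3‑olate (not isolated) | CCCCCCCCCCCCCCCCCC(O[Li])(N(C)OC)C(=C)OC | intermediate
6 | 2‑methoxyicos‑1‑en‑3‑one | CCCCCCCCCCCCCCCCCC(=O)C(=C)OC | intermediate
7 | methyl 2‑hydroxybut‑3‑enoate (racemic) | C=CC(O)C(=O)OC | starting material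
8 | methyl 2‑(tert‑butyldimethylsilyloxy)but‑3‑enoate (racemic) | C=CC(O[Si](C)(C)C(C)(C)C)C(=O)OC | intermediate
9 | [2‑(tert‑butyldimethylsilyloxy)‑1‑methoxybut‑3‑enyloxy]diisobutylalane (not isolated) | C=CC(O[Si](C)(C)C(C)(C)C)C(OC)O[Al](CC(C)C)CC(C)C | intermediate
10 | 2‑(tert‑butyldimethylsilyloxy)but‑3‑enal (racemic) | C=CC(O[Si](C)(C)C(C)(C)C)C=O | intermediate
11 | lithium 2‑methoxyicosa‑1,3‑dien‑3‑olate (enolate geometry not defined, not isolated) | CCCCCCCCCCCCCCCCC=C(O[Li])C(=C)OC | intermediate
12 | 6‑(tert‑butyldimethylsilyloxy)‑4‑hexadecyl‑5‑hydroxy‑2‑methoxyocta‑1,7‑dien‑3‑one (all diastereomers) | CCCCCCCCCCCCCCCCC(C(O)C(O[Si](C)(C)C(C)(C)C)C=C)C(=O)C(=C)OC | intermediate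
13 | 5,6‑bis(tert‑butyldimethylsilyloxy)‑4‑hexadecyl‑2‑methoxyocta‑1,7‑dien‑3‑one (all diastereomers) | CCCCCCCCCCCCCCCCC(C(O[Si](C)(C)C(C)(C)C)C(O[Si](C)(C)C(C)(C)C)C=C)C(=O)C(=C)OC | intermediate
14 | 4,5‑bis(tert‑butyldimethylsilyloxy)‑6‑hexadecyl‑2‑methoxycyclohex‑2‑en‑1‑one (all diastereomers) | CCCCCCCCCCCCCCCCC1C(O[Si](C)(C)C(C)(C)C)C(O[Si](C)(C)C(C)(C)C)C=C(OC)C1=O | intermediate
15 | 6‑hexadecyl‑4,5‑dihydroxy‑2‑methoxycyclohex‑2‑en‑1‑one (all diastereomers) | CCCCCCCCCCCCCCCCC1C(O)C(O)C=C(OC)C1=O | intermediate
16 | 3‑hexadecyl‑5‑methoxycyclohex‑5‑ene‑1,2,4‑trione (racemic, not isolated) | CCCCCCCCCCCCCCCCC1C(=O)C(=O)C=C(OC)C1=O | intermediate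
17 | 3‑hexadecyl‑2‑hydroxy‑5‑methoxycyclohexa‑2,5‑diene‑1,4‑dione | CCCCCCCCCCCCCCCCC1=C(O)C(=O)C=C(OC)C1=O | target

## Step count and risk

Total step count: 9.
Longest linear sequence: 7 steps (1 → 2 → 6 → 12 → 13 → 14 → 15 → 17; the branch 7 → 8 → 10 joins at step 5 and is equally long).

Least certain steps:

**Step 7 (key step).**
- Risk: the alkylidene formed at the vinyl carbinol may not engage the hindered, carbonyl‑conjugated 1,1‑disubstituted enol ether olefin fast enough. Intermolecular cross‑metathesis between vinyl termini and catalyst decomposition, with hydride‑mediated migration of the allylic double bond, would then take over. Diastereomers that must place a silyloxy group or the chain pseudo‑axial may also close more slowly than the others.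
- Fallback (from 13, back at 14): the C3 ketone of 13 is reduced with i‑Bu2AlH (CH2Cl2, −78 °C) to 5,6‑bis(tert‑butyldimethylsilyloxy)‑4‑hexadecyl‑2‑methoxyocta‑1,7‑dien‑3‑ol F1. Its enol ether olefin is no longer conjugated and is an electron‑rich 2‑methoxyalkene of the kind that closes in enol ether–olefin metatheses. Ring closure of F1 with the same ruthenium catalyst should give 4,5‑bis(tert‑butyldimethylsilyloxy)‑6‑hexadecyl‑2‑methoxycyclohex‑2‑en‑1‑ol F2. Oxidation of its allylic hydroxyl (Dess–Martin periodinane, NaHCO3, CH2Cl2) returns the route to 14.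

**Step 5.**
- Risk: proton transfer from the doubly activated α‑position of aldehyde 10 to enolate 11 (with conjugation of the aldehyde double bond), retro‑aldol of the lithium aldolate before the quench, or residual conjugate self‑addition of the enone would each erode conversion.
- Fallback (from 2 and 10, back at 13): the aldol is run at the amide oxidation level, before the enone exists. Deprotonation of 2 with LiN(i‑Pr)2 (THF, −78 °C) and addition to 10 should give 4‑(tert‑butyldimethylsilyloxy)‑2‑hexadecyl‑3‑hydroxy‑N‑methoxy‑N‑methylhex‑5‑enamide F3. Silylation (TBSOTf, 2,6‑lutidine) gives 3,4‑bis(tert‑butyldimethylsilyloxy)‑2‑hexadecyl‑N‑methoxy‑N‑methylhex‑5‑enamide F4. Addition of 1‑methoxyvinyllithium 4 (made from 3 as in step 2) converts the Weinreb amide into 13, bypassing 6 and 12.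

**Step 9.**
- Risk: on addition of Et3N the activated C2 oxygen, which is β to the C4 ketone, may be lost by E1cB elimination faster than it is oxidised, and aromatisation would then remove one of the four ring oxygens. The acidic product may also be sulfenylated by surplus activated DMSO.
- Fallback (from 15, back at 17): only the allylic C1 carbinol of 15 is oxidised with MnO2 (CH2Cl2, rt) to 6‑hexadecyl‑5‑hydroxy‑2‑methoxycyclohex‑2‑ene‑1,4‑dione F5. F5 is the diketo tautomer of an arene and should enolise (a trace of Et3N if needed) to 3‑hexadecyl‑5‑methoxybenzene‑1,2,4‑triol F6. This hydroxyhydroquinone is oxidised to 17 by air or by the MnO2 already present. One alcohol oxidation then suffices and no activated β‑leaving group is generated.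

**Step 8.**
- Risk: β‑elimination of the C2 silyloxy or hydroxyl group across C2–C3 (C3–H is α to the C4 ketone) followed by aromatisation. Slow cleavage of the two crowded vicinal silyl ethers would invite harsher acid, which also threatens the enol ether by hydrolysis.
- Fallback (from 14, back at 17): the elimination is accepted and driven to completion. TsOH·H2O in wet THF at 50 °C should desilylate, eliminate and aromatise 14 to 2‑hexadecyl‑6‑methoxybenzene‑1,4‑diol F7. FeCl3 in aqueous ethanol oxidises it to 2‑hexadecyl‑6‑methoxycyclohexa‑2,5‑diene‑1,4‑dione F8. H2O2/Na2CO3 epoxidises the alkyl‑substituted double bond (the methoxy‑substituted one is deactivated as a vinylogous ester) to 1‑hexadecyl‑3‑methoxy‑7‑oxabicyclo[4.1.0]hept‑3‑ene‑2,5‑dione F9. Cold concentrated H2SO4 then isomerises the epoxide to the 2‑hydroxy‑3‑alkylquinone 17, the classical alkylquinone oxide to hydroxyquinone rearrangement, which puts the lost oxygen back on C2.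

## Further compounds

F1 | step 7 | 5,6‑bis(tert‑butyldimethylsilyloxy)‑4‑hexadecyl‑2‑methoxyocta‑1,7‑dien‑3‑ol (all diastereomers) | CCCCCCCCCCCCCCCCC(C(O[Si](C)(C)C(C)(C)C)C(O[Si](C)(C)C(C)(C)C)C=C)C(O)C(=C)OC
F2 | step 7 | 4,5‑bis(tert‑butyldimethylsilyloxy)‑6‑hexadecyl‑2‑methoxycyclohex‑2‑en‑1‑ol (all diastereomers) | CCCCCCCCCCCCCCCCC1C(O[Si](C)(C)C(C)(C)C)C(O[Si](C)(C)C(C)(C)C)C=C(OC)C1O
F3 | step 5 | 4‑(tert‑butyldimethylsilyloxy)‑2‑hexadecyl‑3‑hydroxy‑N‑methoxy‑N‑methylhex‑5‑enamide (all diastereomers) | CCCCCCCCCCCCCCCCC(C(O)C(O[Si](C)(C)C(C)(C)C)C=C)C(=O)N(C)OC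
F4 | step 5 | 3,4‑bis(tert‑butyldimethylsilyloxy)‑2‑hexadecyl‑N‑methoxy‑N‑methylhex‑5‑enamide (all diastereomers) | CCCCCCCCCCCCCCCCC(C(O[Si](C)(C)C(C)(C)C)C(O[Si](C)(C)C(C)(C)C)C=C)C(=O)N(C)OC
F5 | step 9 | 6‑hexadecyl‑5‑hydroxy‑2‑methoxycyclohex‑2‑ene‑1,4‑dione (all diastereomers) | CCCCCCCCCCCCCCCCC1C(O)C(=O)C=C(OC)C1=O
F6 | step 9 | 3‑hexadecyl‑5‑methoxybenzene‑1,2,4‑triol | CCCCCCCCCCCCCCCCc1c(O)c(O)cc(OC)c1O
F7 | step 8 | 2‑hexadecyl‑6‑methoxybenzene‑1,4‑diol | CCCCCCCCCCCCCCCCc1cc(O)cc(OC)c1O
F8 | step 8 | 2‑hexadecyl‑6‑methoxycyclohexa‑2,5‑diene‑1,4‑dione | CCCCCCCCCCCCCCCCC1=CC(=O)C=C(OC)C1=O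
F9 | step 8 | 1‑hexadecyl‑3‑methoxy‑7‑oxabicyclo[4.1.0]hept‑3‑ene‑2,5‑dione (racemic) | CCCCCCCCCCCCCCCCC12OC1C(=O)C=C(OC)C2=O
A1 | alternative 1 | 2‑hexadecyl‑4‑hydroxy‑3‑isopropoxy‑4‑[(Z)‑2‑methoxyvinyl]cyclobut‑2‑en‑1‑one (racemic) | CCCCCCCCCCCCCCCCC1=C(OC(C)C)C(O)(/C=C\OC)C1=O
A2 | alternative 1 | 3‑hexadecyl‑2‑isopropoxy‑5‑methoxybenzene‑1,4‑diol | CCCCCCCCCCCCCCCCc1c(O)c(OC)cc(O)c1OC(C)C
A3 | alternative 2 | icosane‑2,3‑dione | CCCCCCCCCCCCCCCCCC(=O)C(C)=O
A4 | alternative 2 | 3‑hexadecyl‑2,5‑dihydroxy‑1,4‑benzoquinone | CCCCCCCCCCCCCCCCC1=C(O)C(=O)C=C(O)C1=O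
A5 | alternative 3 | methyl 3,5,7‑trioxotricosanoate | CCCCCCCCCCCCCCCCC(=O)CC(=O)CC(=O)CC(=O)OC
A6 | alternative 3 | methyl 6‑hexadecyl‑2,4‑dihydroxybenzoate | CCCCCCCCCCCCCCCCc1cc(O)cc(O)c1C(=O)OC
A7 | alternative 3 | 5‑hexadecylbenzene‑1,3‑diol | CCCCCCCCCCCCCCCCc1cc(O)cc(O)c1
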